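**Retrosynthetic overview**

- The route rests on the C2=C3 double bond of the pyrrole ring (ring B) of the indole: C3 is taken from an aryl ketone carbon and C2 from an N-formyl carbon, so the bond is made by reductive carbonyl–carbonyl coupling.
- Target ⇒ (C2–Br, electrophilic bromination) 5,6-dibromo-1-methylgramine ⇒ (amide reduction) 5,6-dibromo-N,N,1-trimethylindole-3-carboxamide.
- Indole-3-carboxamide ⇒ (C2=C3, low-valent titanium oxo-amide coupling) ortho-(dimethylaminooxalyl)-N-methylformanilide.
- Formanilide ⇒ (N-formylation, aminolytic lactam opening) 5,6-dibromo-1-methylisatin ⇒ (N-methylation, C5 bromination) 6-bromoisatin.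
- Ring order: the benzene ring (ring A) comes with 6-bromoisatin; the five-membered ring of the isatin is opened and the pyrrole ring (ring B) is closed in the key step.

Key step: step 5

Remark: the target is achiral, so no stereocentre has to be set. Acetic formic anhydride is taken as a separately prepared reagent, and alane is made in the flask from LiAlH4 and AlCl3.

**Route**

Step 1
Reactants: 1 6-bromoisatin
Product: 2 5,6-dibromoisatin
Conditions: Br2 (1.05 equiv), AcOH, 80 °C
Reagents that add atoms: bromine, BrBr
Why: Electrophilic aromatic bromination, in which the ring nitrogen directs para to C5 (meta to the C3 ketone), the position at which isatins brominate first, so one equivalent of bromine should give the 5,6-dibromo pattern with C7 as the minor competing site.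

Step 2
Reactants: 2 5,6-dibromoisatin; 3 iodomethane
Product: 4 5,6-dibromo-1-methylisatin
Conditions: K2CO3, DMF, rt
Reagents that add atoms: iodomethane, CI
Why: N-Alkylation (SN2) of the acidic, imide-like isatin N–H with iodomethane under dry carbonate base, which avoids hydroxide-induced opening of the ring.

Step 3
Reactants: 4 5,6-dibromo-1-methylisatin; 5 dimethylamine
Product: 6 2-[4,5-dibromo-2-(methylamino)phenyl]-N,N-dimethyl-2-oxoacetamide
Conditions: Me2NH (2 M in THF, 5 equiv), THF, rt, sealed vessel; evaporation
Reagents that add atoms: dimethylamine, CNC
Why: Aminolysis (nucleophilic acyl substitution) at the C2 lactam carbonyl, which is activated by the neighbouring C3 ketone and by the electron-poor dibromoanilide leaving group, opens the five-membered ring to the α-ketoamide, and room temperature should keep the amine from displacing the bromine para to the ketone.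

Step 4
Reactants: 6 2-[4,5-dibromo-2-(methylamino)phenyl]-N,N-dimethyl-2-oxoacetamide
Product: 7 N-[4,5-dibromo-2-(2-(dimethylamino)-2-oxoacetyl)phenyl]-N-methylformamide
Conditions: AcOCHO (3 equiv), THF, 0 °C → 40 °C
Reagents that add atoms: acetic formic anhydride, CC(=O)OC=O
Why: N-Formylation by acyl transfer from a mixed anhydride, whose formyl carbonyl is the more electrophilic and less hindered one, so the hindered, hydrogen-bonded N-methylaniline should be formylated selectively, and the only weakly acidic medium should limit reclosure to the isatin.

Step 5
Reactants: 7 N-[4,5-dibromo-2-(2-(dimethylamino)-2-oxoacetyl)phenyl]-N-methylformamide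
Product: 9 5,6-dibromo-N,N,1-trimethylindole-3-carboxamide, via titanium 2,3-diolate 8 (not isolated)
Conditions: TiCl3 (3 equiv), Zn dust (6 equiv), DME, reflux, substrate present from the start ("instant" protocol), stopped at full conversion; filtration through silica
Reagents that add atoms: none
Why: Zinc reduces TiCl3 to low-valent titanium, which transfers electrons to the aryl ketone, the most easily reduced carbonyl of 7 (an aryl α-oxo amide), to give a titanium-bound ketyl or carbanion at the future C3. This carbon adds to the formyl carbon (the future C2) held ortho on the N-methylanilide, a 5-exo-trig closure that forms the C2–C3 bond and the pyrrole ring (ring B) as titanium diolate 8. McMurry-type deoxygenation of the 1,2-diolate, driven by the strong Ti–O bonds and by aromatisation, should then give indole 9; the closest known reaction is the Fürstner indole synthesis, the titanium-mediated oxo-amide coupling of 2-acylanilides. No stereocentre remains in 9, so the uncontrolled configuration of 8 is of no consequence. The step needs intramolecular ketone–formamide coupling to win over pinacol dimerisation, plain reduction of the ketone and reduction of the two C–Br bonds; the rigid 1,5-relation of the two carbonyl carbons across the aryl–N bond, the higher electrophilicity of the formamide compared with the dimethylcarboxamide, and the limited reductant and short contact time of the "instant" protocol should secure this.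

Step 6
Reactants: 9 5,6-dibromo-N,N,1-trimethylindole-3-carboxamide
Product: 10 5,6-dibromo-1-methylgramine [1-(5,6-dibromo-1-methylindol-3-yl)-N,N-dimethylmethanamine]
Conditions: AlH3 (from LiAlH4 and AlCl3, 3:1, THF, 0 °C), THF, 0 °C; aq. KNaC4H4O6 (potassium sodium tartrate) work-up
Reagents that add atoms: none
Why: Amide-to-amine reduction with the electrophilic hydride AlH3, which binds the electron-rich (vinylogous urea) carboxamide oxygen, delivers hydride and reduces the derived iminium ion, and which at 0 °C should leave the aryl C–Br bonds untouched, unlike LiAlH4 at reflux.

Step 7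
Reactants: 10 5,6-dibromo-1-methylgramine
Product: 11 2,5,6-tribromo-1-methylgramine
Conditions: CF3CO2H (1.1 equiv), CH2Cl2, 0 °C; then NBS (1.05 equiv), 0 °C → rt, dark; aq. NaHCO3/Na2S2O3 work-up
Reagents that add atoms: N-bromosuccinimide, O=C1CCC(=O)N1Br
Why: Electrophilic aromatic bromination of a 3-substituted N-methylindole at C2, the only free position of the pyrrole ring, with the amine carried as its trifluoroacetate so that NBS should not oxidise the nitrogen and ipso attack at C3 cannot end in retro-Mannich loss of the side chain, while the two ring bromines deactivate ring A against further bromination.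

**Compound list**

1 | 6-bromoisatin | O=C1Nc2cc(Br)ccc2C1=O | starting material
2 | 5,6-dibromoisatin | O=C1Nc2cc(Br)c(Br)cc2C1=O | intermediate
3 | iodomethane | CI | starting material
4 | 5,6-dibromo-1-methylisatin | CN1C(=O)C(=O)c2cc(Br)c(Br)cc21 | intermediate
5 | dimethylamine | CNC | starting material
6 | 2-[4,5-dibromo-2-(methylamino)phenyl]-N,N-dimethyl-2-oxoacetamide | CNc1cc(Br)c(Br)cc1C(=O)C(=O)N(C)C | intermediate
7 | N-[4,5-dibromo-2-(2-(dimethylamino)-2-oxoacetyl)phenyl]-N-methylformamide | O=CN(C)c1cc(Br)c(Br)cc1C(=O)C(=O)N(C)C | intermediate
8 | titanium-bound 2,3-diolate of 5,6-dibromo-2,3-dihydroxy-N,N,1-trimethylindoline-3-carboxamide (drawn as the free diol; configuration at C2 and C3 not controlled, both centres vanish on deoxygenation) | CN(C)C(=O)C1(O)C(O)N(C)c2cc(Br)c(Br)cc21 | intermediate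
9 | 5,6-dibromo-N,N,1-trimethylindole-3-carboxamide | CN(C)C(=O)c1cn(C)c2cc(Br)c(Br)cc12 | intermediate
10 | 5,6-dibromo-1-methylgramine | CN(C)Cc1cn(C)c2cc(Br)c(Br)cc12 | intermediate
11 | 2,5,6-tribromo-1-methylgramine | CN(C)Cc1c(Br)n(C)c2cc(Br)c(Br)cc12 | target

**Count**

Total steps: 7. Longest linear sequence: 7 steps (1 → 2 → 4 → 6 → 7 → 9 → 10 → 11).

**Steps most likely to fail**

1. Step 5. The chelating α-ketoamide may take up two electrons to give a titanium enediolate that is only protonated on work-up, so the ketone is reduced to the carbinol without C–C bond formation. Intermolecular pinacol coupling or reductive loss of aryl bromine may also compete. Fallback, setting out from 4 and giving up the carbonyl coupling: the isatin is reduced with BH3·THF (THF, 0 °C → rt, acidic work-up). The lactam carbonyl goes to CH2, the ketone to the carbinol, and dehydration gives 5,6-dibromo-1-methylindole F1. Mannich aminomethylation of F1 at C3 with dimethylmethyleneiminium iodide (Eschenmoser's salt) in MeCN at rt should then give 10, where the route is rejoined.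

2. Step 7. NBS may oxidise the tertiary amine, ipso bromination at C3 may expel the aminomethyl side chain, or the ammonium-substituted, doubly brominated indole may react too slowly. Fallback, setting out from 9 and moving the bromination before the reduction: the C3 carboxamide directs lithiation to C2 with LiN(iPr)2 in THF at −78 °C (an amide base, so no bromine–lithium exchange). Quenching with BrCCl2CCl2Br should give 2,5,6-tribromo-N,N,1-trimethylindole-3-carboxamide F2. Reduction of F2 with AlH3 under the conditions of step 6 should give 11 directly.

3. Step 4. Acyl transfer to the hindered, hydrogen-bonded N-methylaniline nitrogen may be slow, and the acid set free may promote reclosure to isatin 4 with loss of dimethylamine. Fallback, setting out from 2 and changing the order of N-substitution: the N–H isatin 2 is opened with dimethylamine (THF, rt) to 2-(2-amino-4,5-dibromophenyl)-N,N-dimethyl-2-oxoacetamide F3. The unhindered primary aniline of F3 is formylated with acetic formic anhydride to N-[4,5-dibromo-2-(2-(dimethylamino)-2-oxoacetyl)phenyl]formamide F4. The acidic formanilide N–H of F4 is then methylated with iodomethane 3 and K2CO3 in DMF to give 7, where the route is rejoined.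

**Further compounds**

F1 | step 5 | 5,6-dibromo-1-methylindole | Cn1ccc2cc(Br)c(Br)cc21
F2 | step 7 | 2,5,6-tribromo-N,N,1-trimethylindole-3-carboxamide | CN(C)C(=O)c1c(Br)n(C)c2cc(Br)c(Br)cc12
F3 | step 4 | 2-(2-amino-4,5-dibromophenyl)-N,N-dimethyl-2-oxoacetamide | Nc1cc(Br)c(Br)cc1C(=O)C(=O)N(C)C
F4 | step 4 | N-[4,5-dibromo-2-(2-(dimethylamino)-2-oxoacetyl)phenyl]formamide | O=CNc1cc(Br)c(Br)cc1C(=O)C(=O)N(C)C
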